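## Retrosynthetic overview

1. Target 18 ⇒ dihydropyran 16: Br at C3 and OH at the hemiketal carbon C2 are added across the C2=C3 enol ether, and C3 is then settled by bromide exchange.
2. 16 ⇒ acetate 14 (key step): oxane O1, C2 and the C2 methyl are the ester oxygen, carbonyl carbon and methyl of an acetate; the C2–C3 ring bond is made as C2=C3 by carbonyl methylenation and enol-ether ring-closing metathesis onto the allyl group (C3, C4).
3. 14 ⇒ lactol 10 ⇒ chlorolactone 9: the E-bromoalkene comes from a Takai olefination; the C(CH3)Cl centre comes from enolate chlorination trans to allyl on a γ-butyrolactone template.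
4. 9 ⇒ (S)-4-allylbutyrolactone 6 ⇒ cyclopropane-fused lactone 3 + vinyl Grignard 4 ⇒ (S)-epichlorohydrin 1 + diethyl malonate 2.
5. Ring order: cyclopropane and γ-lactone as temporary template rings (step 1; opened in steps 2 and 7), then the oxane (step 9), the only ring of the target.

Key step: step 9

Remark: 18 is the hemiketal chair with OH axial at C2 and Br, the C2 methyl and the side chain equatorial; because Br+ is expected to add axially to the enol ether (trans to the side chain), C3 is set by bromide equilibration in step 11, not by the bromohydroxylation alone.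

## Route

Step 1
Reactants: 1 (S)-epichlorohydrin; 2 diethyl malonate
Product: 3 ethyl (1R,5S)-2-oxo-3-oxabicyclo[3.1.0]hexane-1-carboxylate
Conditions: NaOEt, EtOH, 0 °C then reflux
Reagents that add atoms: none
Why: Tandem malonate alkylation–cyclopropanation–lactonisation: the malonate anion opens the epoxide at its CH2 end, the alkoxide recloses an epoxide with loss of chloride, the malonate anion then closes the cyclopropane 3-exo-tet with inversion at the stereocentre and the freed alkoxide lactonises, so C5 of 3 derives from 1 and the cis ring fusion is enforced.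

Step 2
Reactants: 3 ethyl (1R,5S)-2-oxo-3-oxabicyclo[3.1.0]hexane-1-carboxylate; 4 vinylmagnesium bromide
Product: 5 ethyl (4S)-2-oxo-4-(prop-2-en-1-yl)oxolane-3-carboxylate (both C3 epimers)
Conditions: CuI (20 mol%), THF, −30 °C; aq. NH4Cl
Reagents that add atoms: none
Why: Copper-catalysed homoconjugate addition of the Grignard reagent opens the doubly activated cyclopropane at its unsubstituted CH2 carbon, which together with the vinyl group becomes the allyl chain; C4 is not involved and C3 is a freely epimerising malonate-type centre.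

Step 3
Reactants: 5 ethyl (4S)-2-oxo-4-(prop-2-en-1-yl)oxolane-3-carboxylate
Product: 6 (4S)-4-(prop-2-en-1-yl)oxolan-2-one
Conditions: LiCl, H2O, DMSO, 140 °C
Reagents that add atoms: none
Why: Krapcho dealkoxycarbonylation removes the malonate-type ester as CO2 and ethanol and leaves the non-acidic C4 stereocentre untouched.

Step 4
Reactants: 6 (4S)-4-(prop-2-en-1-yl)oxolan-2-one; 7 iodomethane
Product: 8 (3S,4S)-3-methyl-4-(prop-2-en-1-yl)oxolan-2-one
Conditions: LiN(i-Pr)2, THF, −78 °C; then MeI, −78 to −40 °C
Reagents that add atoms: none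
Why: Lactone enolate alkylation, with methyl entering trans to the C4 allyl group; this centre is made planar again in step 5, so its epimer ratio does not matter.

Step 5
Reactants: 8 (3S,4S)-3-methyl-4-(prop-2-en-1-yl)oxolan-2-one
Product: 9 (3S,4R)-3-chloro-3-methyl-4-(prop-2-en-1-yl)oxolan-2-one
Conditions: LiN(i-Pr)2, THF, −78 °C; then N-chlorosuccinimide, −78 to −40 °C
Reagents that add atoms: N-chlorosuccinimide, O=C1CCC(=O)N1Cl
Why: Electrophilic chlorination of the tetrasubstituted lithium enolate: on the nearly flat five-membered ring the chlorine donor approaches the face opposite the adjacent allyl group, so the quaternary centre should form with Cl trans and CH3 cis to allyl (substrate control by C4).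

Step 6
Reactants: 9 (3S,4R)-3-chloro-3-methyl-4-(prop-2-en-1-yl)oxolan-2-one
Product: 10 (3S,4R)-3-chloro-3-methyl-4-(prop-2-en-1-yl)oxolan-2-ol (both anomers)
Conditions: i-Bu2AlH, CH2Cl2, −78 °C; aq. potassium sodium tartrate
Reagents that add atoms: none
Why: Partial reduction of the lactone to the lactol, the aluminium hemiacetal being stable at −78 °C; the neighbouring centre is quaternary and cannot epimerise.

Step 7
Reactants: 10 (3S,4R)-3-chloro-3-methyl-4-(prop-2-en-1-yl)oxolan-2-ol; 11 bromoform
Product: 12 (2R,3S,4E)-5-bromo-3-chloro-3-methyl-2-(prop-2-en-1-yl)pent-4-en-1-ol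
Conditions: CrBr2, THF, 0 to 40 °C
Reagents that add atoms: none
Why: Takai olefination on the hydroxy aldehyde tautomer of the lactol: the geminal dichromium species formed from bromoform and divalent chromium adds to the aldehyde and eliminates to the E-bromoalkene, the bulky quaternary α-carbon favouring E and CrBr2 excluding chloride scrambling.

Step 8
Reactants: 12 (2R,3S,4E)-5-bromo-3-chloro-3-methyl-2-(prop-2-en-1-yl)pent-4-en-1-ol; 13 acetic anhydride
Product: 14 (2R,3S,4E)-5-bromo-3-chloro-3-methyl-2-(prop-2-en-1-yl)pent-4-en-1-yl acetate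
Conditions: pyridine, 4-dimethylaminopyridine (cat.), CH2Cl2, 0 °C
Reagents that add atoms: none
Why: Acylation of the primary alcohol installs the acetate whose carbonyl carbon, methyl group and ester oxygen become C2, the C2 methyl and O1 of the oxane.

Step 9
Reactants: 14 (2R,3S,4E)-5-bromo-3-chloro-3-methyl-2-(prop-2-en-1-yl)pent-4-en-1-yl acetate
Product: 16 (3R)-3-[(2S,3E)-4-bromo-2-chlorobut-3-en-2-yl]-6-methyl-3,4-dihydro-2H-pyran, via isopropenyl ether 15 (not isolated)
Conditions: Cp2TiMe2 (3 equiv), toluene, 65 °C, dark; filtration through basic Al2O3; then second-generation Grubbs catalyst RuCl2(=CHPh)(PCy3)(H2IMes) (10 mol%), toluene, 60 °C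
Reagents that add atoms: none
Why: On heating, Cp2TiMe2 loses methane to give the titanium methylidene Cp2Ti=CH2, which adds across the acetate C=O to an oxatitanacyclobutane and collapses to isopropenyl ether 15 and titanocene oxide (Petasis ester methylenation). The ruthenium benzylidene then loads onto the monosubstituted allyl alkene, the new alkylidene adds to the 1,1-disubstituted enol ether through a ruthenacyclobutane, and cycloreversion releases ethylene; the closest known reaction type is enol ether–olefin ring-closing metathesis to cyclic enol ethers. The single ring, the six-membered 3,4-dihydro-2H-pyran, is closed by ring-closing metathesis that makes the endocyclic C2=C3 bond (target numbering) between the former acetate carbon and the internal allyl carbon, so that O1, C2 and the C2 methyl all come from the acetate. No stereocentre is formed, and the two existing ones are remote from the reacting atoms. The step needs chemoselectivity twice: the neutral, non-Lewis-acidic titanium reagent should leave the tertiary allylic chloride and the bromoalkene alone, and the ruthenium alkylidene should close on the enol ether and not on the E-bromoalkene, which is 1,2-disubstituted, electron-poor and sits directly on the quaternary C(CH3)Cl carbon.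

Step 10
Reactants: 16 (3R)-3-[(2S,3E)-4-bromo-2-chlorobut-3-en-2-yl]-6-methyl-3,4-dihydro-2H-pyran
Product: 17 (2R,3R,5R)-3-bromo-5-[(2S,3E)-4-bromo-2-chlorobut-3-en-2-yl]-2-methyloxan-2-ol
Conditions: N-bromosuccinimide, NaHCO3, THF–H2O (4:1), 0 °C
Reagents that add atoms: N-bromosuccinimide, O=C1CCC(=O)N1Br; water, O
Why: Bromohydroxylation of the enol ether, Br+ going to the nucleophilic C3 and water to the C2 oxocarbenium ion; bromine should enter axially on the half-chair, anti to the pseudoaxial C4–H bond and so trans to the pseudoequatorial C5 side chain (substrate control, Fürst–Plattner-type), water then adds trans-diaxially and the hemiketal centre settles with OH axial (anomeric effect), giving mainly the 3-epimer 17 beside some 18.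

Step 11
Reactants: 17 (2R,3R,5R)-3-bromo-5-[(2S,3E)-4-bromo-2-chlorobut-3-en-2-yl]-2-methyloxan-2-ol
Product: 18 (2R,3S,5R)-3-bromo-5-[(2S,3E)-4-bromo-2-chlorobut-3-en-2-yl]-2-methyloxan-2-ol
Conditions: LiBr, acetone, 25 °C
Reagents that add atoms: lithium bromide, [Li+].[Br-]
Why: Degenerate SN2 bromide exchange at the α-bromo ketone carbon of the ring-opened δ-hydroxy ketone tautomer inverts C3 reversibly (halide-mediated epimerisation of an α-halo ketone), and reclosure should collect the material in the most stable chair, with Br, the C2 methyl and the C5 side chain equatorial and the C2 OH axial, which is 18; C5 and the C(CH3)Cl centre are not touched.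

## Compound list

1 | (S)-epichlorohydrin, (2S)-2-(chloromethyl)oxirane | ClC[C@@H]1CO1 | starting material
2 | diethyl malonate | CCOC(=O)CC(=O)OCC | starting material
3 | ethyl (1R,5S)-2-oxo-3-oxabicyclo[3.1.0]hexane-1-carboxylate | O=C1OC[C@H]2C[C@@]12C(=O)OCC | intermediate
4 | vinylmagnesium bromide | C=C[Mg]Br | starting material
5 | ethyl (4S)-2-oxo-4-(prop-2-en-1-yl)oxolane-3-carboxylate (both C3 epimers) | CCOC(=O)C1C(=O)OC[C@H]1CC=C | intermediate
6 | (4S)-4-(prop-2-en-1-yl)oxolan-2-one | O=C1OC[C@@H](CC=C)C1 | intermediate
7 | iodomethane | CI | starting material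
8 | (3S,4S)-3-methyl-4-(prop-2-en-1-yl)oxolan-2-one | O=C1OC[C@@H](CC=C)[C@@H]1C | intermediate
9 | (3S,4R)-3-chloro-3-methyl-4-(prop-2-en-1-yl)oxolan-2-one | O=C1OC[C@@H](CC=C)[C@]1(C)Cl | intermediate
10 | (3S,4R)-3-chloro-3-methyl-4-(prop-2-en-1-yl)oxolan-2-ol (both anomers) | OC1OC[C@@H](CC=C)[C@]1(C)Cl | intermediate
11 | bromoform | BrC(Br)Br | starting material
12 | (2R,3S,4E)-5-bromo-3-chloro-3-methyl-2-(prop-2-en-1-yl)pent-4-en-1-ol | OC[C@@H](CC=C)[C@](C)(Cl)/C=C/Br | intermediate
13 | acetic anhydride | CC(=O)OC(C)=O | starting material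
14 | (2R,3S,4E)-5-bromo-3-chloro-3-methyl-2-(prop-2-en-1-yl)pent-4-en-1-yl acetate | CC(=O)OC[C@@H](CC=C)[C@](C)(Cl)/C=C/Br | intermediate
15 | (1E,3S,4R)-1-bromo-3-chloro-3-methyl-4-[(prop-1-en-2-yloxy)methyl]hepta-1,6-diene | CC(=C)OC[C@@H](CC=C)[C@](C)(Cl)/C=C/Br | intermediate
16 | (3R)-3-[(2S,3E)-4-bromo-2-chlorobut-3-en-2-yl]-6-methyl-3,4-dihydro-2H-pyran | CC1=CC[C@H](CO1)[C@](C)(Cl)/C=C/Br | intermediate
17 | (2R,3R,5R)-3-bromo-5-[(2S,3E)-4-bromo-2-chlorobut-3-en-2-yl]-2-methyloxan-2-ol | C[C@@](Cl)(/C=C/Br)[C@H]1CO[C@@](C)(O)[C@H](Br)C1 | intermediate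
18 | (2R,3S,5R)-3-bromo-5-[(2S,3E)-4-bromo-2-chlorobut-3-en-2-yl]-2-methyloxan-2-ol | C[C@@](Cl)(/C=C/Br)[C@H]1CO[C@@](C)(O)[C@@H](Br)C1 | target

## Step count and risks

Total steps: 11. Longest linear sequence: 11 steps (1 to 18).

The three steps most likely to fail:

**Step 9 (key step).** Once the ruthenium alkylidene sits on the allyl terminus it may close a five-membered ring onto the bromoalkene, expelling a bromomethylidene that deactivates the catalyst, faster than it closes the six-membered ring onto the hindered enol ether. The tertiary allylic chloride may also ionise during the heated titanium stage. The fallback closes the ring before the bromoalkene exists.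
- It sets out from chlorolactone 9. LiBH4 reduction should give (2S,3R)-2-chloro-2-methyl-3-(prop-2-en-1-yl)butane-1,4-diol F1.
- Acetylation of the less hindered hydroxyl (vinyl acetate with Candida antarctica lipase B, or AcCl with 2,4,6-collidine at −78 °C) should give (2R,3S)-3-chloro-4-hydroxy-3-methyl-2-(prop-2-en-1-yl)butyl acetate F2.
- TBSCl and imidazole should give the silyl ether (2R,3S)-4-{[tert-butyl(dimethyl)silyl]oxy}-3-chloro-3-methyl-2-(prop-2-en-1-yl)butyl acetate F3.
- Cp2TiMe2 methylenation to the isopropenyl ether tert-butyl{[(2S,3R)-2-chloro-2-methyl-3-[(prop-1-en-2-yloxy)methyl]hex-5-en-1-yl]oxy}dimethylsilane F4 (not isolated), followed by ring-closing metathesis with no competing alkene in the molecule, should give tert-butyl{[(2S)-2-chloro-2-[(3R)-6-methyl-3,4-dihydro-2H-pyran-3-yl]propyl]oxy}dimethylsilane F5.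
- Bu4NF buffered with AcOH should free (2S)-2-chloro-2-[(3R)-6-methyl-3,4-dihydro-2H-pyran-3-yl]propan-1-ol F6, and Dess–Martin periodinane with NaHCO3 should give (2S)-2-chloro-2-[(3R)-6-methyl-3,4-dihydro-2H-pyran-3-yl]propanal F7.
- Takai olefination of F7 (CrBr2, CHBr3) comes back to the route at 16.

**Step 11.** The equilibrium between the C3 epimers may not lie far enough on the side of the equatorial bromide, or exchange may be slow because little open-chain α-bromo ketone is present. The fallback replaces thermodynamic equilibration by one stereospecific inversion. It sets out from 16: N-iodosuccinimide in wet THF should add trans-diaxially, with the same facial preference as in step 10, to give the axial iodide (2R,3R,5R)-5-[(2S,3E)-4-bromo-2-chlorobut-3-en-2-yl]-3-iodo-2-methyloxan-2-ol F8. One equivalent of Bu4NBr in acetone, with short contact, should then displace iodide with inversion on the ring-opened α-iodo ketone and come back to the route at 18 before bromide–bromide exchange sets in.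

**Step 7.** The α-quaternary lactol may offer too little open-chain aldehyde to the chromium reagent, and divalent chromium may then reduce the C–Cl bond instead. The fallback olefinates a free aldehyde. It sets out from 9, goes through diol F1 and mono-acetate F2 as above, and oxidises F2 with Dess–Martin periodinane to (2R,3S)-3-chloro-3-methyl-4-oxo-2-(prop-2-en-1-yl)butyl acetate F9. Takai olefination of F9 (CrBr2, CHBr3) comes back to the route at 14.

Further compounds
F1 | step 9 | (2S,3R)-2-chloro-2-methyl-3-(prop-2-en-1-yl)butane-1,4-diol | OC[C@@H](CC=C)[C@](C)(Cl)CO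
F2 | step 9 | (2R,3S)-3-chloro-4-hydroxy-3-methyl-2-(prop-2-en-1-yl)butyl acetate | CC(=O)OC[C@@H](CC=C)[C@](C)(Cl)CO
F3 | step 9 | (2R,3S)-4-{[tert-butyl(dimethyl)silyl]oxy}-3-chloro-3-methyl-2-(prop-2-en-1-yl)butyl acetate | CC(=O)OC[C@@H](CC=C)[C@](C)(Cl)CO[Si](C)(C)C(C)(C)C
F4 | step 9 | tert-butyl{[(2S,3R)-2-chloro-2-methyl-3-[(prop-1-en-2-yloxy)methyl]hex-5-en-1-yl]oxy}dimethylsilane | CC(=C)OC[C@@H](CC=C)[C@](C)(Cl)CO[Si](C)(C)C(C)(C)C
F5 | step 9 | tert-butyl{[(2S)-2-chloro-2-[(3R)-6-methyl-3,4-dihydro-2H-pyran-3-yl]propyl]oxy}dimethylsilane | CC1=CC[C@H](CO1)[C@](C)(Cl)CO[Si](C)(C)C(C)(C)C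
F6 | step 9 | (2S)-2-chloro-2-[(3R)-6-methyl-3,4-dihydro-2H-pyran-3-yl]propan-1-ol | CC1=CC[C@H](CO1)[C@](C)(Cl)CO
F7 | step 9 | (2S)-2-chloro-2-[(3R)-6-methyl-3,4-dihydro-2H-pyran-3-yl]propanal | CC1=CC[C@H](CO1)[C@](C)(Cl)C=O
F8 | step 11 | (2R,3R,5R)-5-[(2S,3E)-4-bromo-2-chlorobut-3-en-2-yl]-3-iodo-2-methyloxan-2-ol | C[C@@](Cl)(/C=C/Br)[C@H]1CO[C@@](C)(O)[C@H](I)C1
F9 | step 7 | (2R,3S)-3-chloro-3-methyl-4-oxo-2-(prop-2-en-1-yl)butyl acetate | CC(=O)OC[C@@H](CC=C)[C@](C)(Cl)C=O
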